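**Retrosynthetic overview**
1. Target 18 is cut at the bond between the bridging CH2 and ring B: Michael addition of the enol of propionylfilicinic acid 16 to the o-quinone methide 17 released from the phenolic Mannich base 12.
2. 12 comes from a Mannich aminomethylation (CH2O, Me2NH) of the ring A ketone 11 at its only free ring carbon.
3. 11 comes from 2,4,6-trihydroxybenzaldehyde 1: chelation-controlled bis-MOM protection, CHO to CH3, phenol-directed ortho-formylation, O-methylation, n-PrMgBr addition/oxidation, MOM removal.
4. 16 comes from gem-C-dimethylation of flopropione 14, itself from Friedel–Crafts propionylation of phloroglucinol 13.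
5. No ring is built: ring A (from 1) and ring B (from 13) are bought as benzene rings; ring B is dearomatised in step 10, before the union in step 11.

Assumption: the target has no stereocentre and is achiral, so no enantiocontrol is needed; it is drawn as the enol tautomer of the given SMILES.

**Route**

Step 1
Reactants: 1 2,4,6-trihydroxybenzaldehyde
Product: 2 2-hydroxy-4,6-bis(methoxymethoxy)benzaldehyde
Conditions: MOMCl (2.2 equiv), i-Pr2NEt (2.5 equiv), CH2Cl2, 0 °C to rt
Reagents that add atoms: chloromethyl methyl ether (MOMCl), COCCl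
Why: Williamson-type O-alkylation in which the one hydroxyl hydrogen-bonded to the formyl group stays unreactive, and since both ortho hydroxyls of 1 are equivalent only one bis-ether can form.

Step 2
Reactants: 2 2-hydroxy-4,6-bis(methoxymethoxy)benzaldehyde
Product: 5 3,5-bis(methoxymethoxy)-2-methylphenol, via aryl ethyl carbonate 3 (not isolated), via o-quinone methide 4 (not isolated)
Conditions: ClCO2Et, Et3N, THF, 0 °C; then NaBH4, H2O/THF, 0 °C to rt; aq. NH4Cl work-up
Reagents that add atoms: none
Why: Chloroformate/borohydride deoxygenation of a salicylaldehyde, in which aldehyde reduction triggers carbonate transfer and 1,4-elimination to 4, which takes up hydride by conjugate reduction, all under non-acidic conditions that spare the MOM ethers.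

Step 3
Reactants: 5 3,5-bis(methoxymethoxy)-2-methylphenol
Product: 7 2-hydroxy-4,6-bis(methoxymethoxy)-3-methylbenzaldehyde, via salicyl alcohol 6 (not isolated)
Conditions: MgCl2 (2 equiv), Et3N (4 equiv), (CH2O)n (6 equiv), MeCN, reflux; aq. NH4Cl work-up
Reagents that add atoms: paraformaldehyde (as formaldehyde), C=O
Why: Magnesium-mediated ortho-formylation (Casiraghi–Skattebøl), in which formaldehyde is delivered inside the magnesium phenoxide chelate to the only free ortho carbon and the resulting salicyl alcohol 6 is oxidised by Oppenauer-type hydride transfer to a second formaldehyde.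

Step 4
Reactants: 7 2-hydroxy-4,6-bis(methoxymethoxy)-3-methylbenzaldehyde
Product: 8 2-methoxy-4,6-bis(methoxymethoxy)-3-methylbenzaldehyde
Conditions: MeI (3 equiv), K2CO3 (3 equiv), DMF, rt to 40 °C
Reagents that add atoms: iodomethane (MeI), CI
Why: Williamson ether synthesis on the single free phenol, which fixes the methoxy group between the methyl group and the future acyl group.

Step 5
Reactants: 8 2-methoxy-4,6-bis(methoxymethoxy)-3-methylbenzaldehyde
Product: 9 1-[2-methoxy-4,6-bis(methoxymethoxy)-3-methylphenyl]butan-1-ol (racemic)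
Conditions: n-PrMgBr (1.5 equiv), THF, 0 °C to rt; then H2O
Reagents that add atoms: n-propylmagnesium bromide, CCC[Mg]Br
Why: Grignard 1,2-addition to the aldehyde, whose new carbinol stereocentre forms as a racemate and is erased by the oxidation in step 6.

Step 6
Reactants: 9 1-[2-methoxy-4,6-bis(methoxymethoxy)-3-methylphenyl]butan-1-ol
Product: 10 1-[2-methoxy-4,6-bis(methoxymethoxy)-3-methylphenyl]butan-1-one
Conditions: (n-Pr)4N[RuO4] (5 mol %), N-methylmorpholine N-oxide (1.5 equiv), 4 Å molecular sieves, CH2Cl2, rt
Reagents that add atoms: none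
Why: Ley–Griffith oxidation of a secondary benzylic alcohol under neutral conditions, which keeps the MOM ethers and the acid-sensitive electron-rich benzylic position intact.

Step 7
Reactants: 10 1-[2-methoxy-4,6-bis(methoxymethoxy)-3-methylphenyl]butan-1-one
Product: 11 1-(4,6-dihydroxy-2-methoxy-3-methylphenyl)butan-1-one
Conditions: 3 M HCl, MeOH, 50 °C
Reagents that add atoms: none
Why: Acid-catalysed acetal methanolysis removes both MOM groups, with methanol trapping the CH2O units so they cannot bridge the electron-rich ring, while the aryl methyl ether and ketone are inert.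

Step 8
Reactants: 11 1-(4,6-dihydroxy-2-methoxy-3-methylphenyl)butan-1-one
Product: 12 1-{3-[(dimethylamino)methyl]-2,4-dihydroxy-6-methoxy-5-methylphenyl}butan-1-one
Conditions: 37 % aq. CH2O (1.5 equiv), 40 % aq. Me2NH (1.5 equiv), EtOH, 0 °C to rt
Reagents that add atoms: formaldehyde, C=O; dimethylamine, CNC
Why: Phenolic Mannich reaction, in which the iminium ion attacks the only unsubstituted ring carbon (flanked by two hydroxyls), and excess reagent at low temperature prevents diarylmethane formation.

Step 9
Reactants: 13 phloroglucinol (benzene-1,3,5-triol)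
Product: 14 1-(2,4,6-trihydroxyphenyl)propan-1-one (flopropione)
Conditions: EtCOCl (1.1 equiv), AlCl3 (3.5 equiv), PhNO2/CH2Cl2, 0 to 45 °C; then ice/aq. HCl
Reagents that add atoms: propionyl chloride, CCC(=O)Cl
Why: Friedel–Crafts acylation of a threefold-symmetric arene gives one mono-ketone, and the acyl group deactivates the ring against a second acylation.

Step 10
Reactants: 14 1-(2,4,6-trihydroxyphenyl)propan-1-one
Product: 16 3,5-dihydroxy-6,6-dimethyl-2-propanoylcyclohexa-2,4-dien-1-one (propionylfilicinic acid), via mono-C-methyl ketone 15 (not isolated)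
Conditions: NaOMe (4 equiv), MeI (2.3 equiv), MeOH, 0 °C to rt; then aq. HCl
Reagents that add atoms: iodomethane (MeI), CI
Why: C-alkylation of the ambident phloroglucinol polyanion, in which the second methylation at the same ring carbon dearomatises the ring to the stable vinylogous acid (gem-dimethylation to the acylfilicinic acid).

Step 11
Reactants: 12 1-{3-[(dimethylamino)methyl]-2,4-dihydroxy-6-methoxy-5-methylphenyl}butan-1-one; 16 propionylfilicinic acid (1.2 equiv)
Product: 18 Aspidin PB, via o-quinone methide 17 (not isolated)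
Conditions: 1,4-dioxane, 90–100 °C, N2 stream; non-basic work-up (dilute aq. HCl wash)
Reagents that add atoms: none
Why: The acidic triketone 16 protonates the benzylic amine, thermal loss of Me2NH gives o-quinone methide 17, and intermolecular Michael addition of the only nucleophilic carbon of 16 to its exocyclic CH2 rearomatises ring A; no stereocentre is formed.

**Compound list**
1 | 2,4,6-trihydroxybenzaldehyde | O=Cc1c(O)cc(O)cc1O | starting material
2 | 2-hydroxy-4,6-bis(methoxymethoxy)benzaldehyde | O=Cc1c(O)cc(OCOC)cc1OCOC | intermediate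
3 | ethyl 2-formyl-3,5-bis(methoxymethoxy)phenyl carbonate | CCOC(=O)Oc1cc(OCOC)cc(OCOC)c1C=O | intermediate
4 | 3,5-bis(methoxymethoxy)-6-methylidenecyclohexa-2,4-dien-1-one | C=C1C(=O)C=C(OCOC)C=C1OCOC | intermediate
5 | 3,5-bis(methoxymethoxy)-2-methylphenol | Cc1c(O)cc(OCOC)cc1OCOC | intermediate
6 | 2-(hydroxymethyl)-3,5-bis(methoxymethoxy)-6-methylphenol | OCc1c(O)c(C)c(OCOC)cc1OCOC | intermediate
7 | 2-hydroxy-4,6-bis(methoxymethoxy)-3-methylbenzaldehyde | O=Cc1c(O)c(C)c(OCOC)cc1OCOC | intermediate
8 | 2-methoxy-4,6-bis(methoxymethoxy)-3-methylbenzaldehyde | O=Cc1c(OC)c(C)c(OCOC)cc1OCOC | intermediate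
9 | 1-[2-methoxy-4,6-bis(methoxymethoxy)-3-methylphenyl]butan-1-ol (racemic) | CCCC(O)c1c(OC)c(C)c(OCOC)cc1OCOC | intermediate
10 | 1-[2-methoxy-4,6-bis(methoxymethoxy)-3-methylphenyl]butan-1-one | CCCC(=O)c1c(OC)c(C)c(OCOC)cc1OCOC | intermediate
11 | 1-(4,6-dihydroxy-2-methoxy-3-methylphenyl)butan-1-one | CCCC(=O)c1c(O)cc(O)c(C)c1OC | intermediate
12 | 1-{3-[(dimethylamino)methyl]-2,4-dihydroxy-6-methoxy-5-methylphenyl}butan-1-one | CCCC(=O)c1c(O)c(CN(C)C)c(O)c(C)c1OC | intermediate
13 | phloroglucinol (benzene-1,3,5-triol) | Oc1cc(O)cc(O)c1 | starting material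
14 | 1-(2,4,6-trihydroxyphenyl)propan-1-one (flopropione) | CCC(=O)c1c(O)cc(O)cc1O | intermediate
15 | 1-(2,4,6-trihydroxy-3-methylphenyl)propan-1-one | CCC(=O)c1c(O)cc(O)c(C)c1O | intermediate
16 | 3,5-dihydroxy-6,6-dimethyl-2-propanoylcyclohexa-2,4-dien-1-one (propionylfilicinic acid) | CCC(=O)C1=C(O)C=C(O)C(C)(C)C1=O | intermediate
17 | 4-butanoyl-5-hydroxy-3-methoxy-2-methyl-6-methylidenecyclohexa-2,4-dien-1-one | CCCC(=O)C1=C(O)C(=C)C(=O)C(C)=C1OC | intermediate
18 | Aspidin PB, 4-[(3-butanoyl-2,6-dihydroxy-4-methoxy-5-methylphenyl)methyl]-3,5-dihydroxy-6,6-dimethyl-2-propanoylcyclohexa-2,4-dien-1-one | CCCC(=O)c1c(O)c(CC2=C(O)C(C)(C)C(=O)C(C(=O)CC)=C2O)c(O)c(C)c1OC | target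

**Step count**
Total steps: 11. Longest linear sequence: 9 (steps 1–8, then 11); the ring B branch is steps 9–10.

**Three steps most likely to fail, with fallbacks**

Step 10 (gem-dimethylation). Ketone 14 has two free ring carbons, so mono-, 3,5-di-, tri- and O-methylated by-products can lower the yield of 16. The fallback sets out from 13 and blocks one carbon first. Double Friedel–Crafts acetylation (Ac2O, BF3·OEt2, 80 °C) gives 2,4-diacetylphloroglucinol F1, which has a single free ring carbon. NaOMe/MeI in MeOH can then only place both methyl groups on that carbon, giving 2,4-diacetyl-3,5-dihydroxy-6,6-dimethylcyclohexa-2,4-dien-1-one (diacetylfilicinic acid) F2. Hot aqueous H2SO4 (about 80 %, 80 °C) strips both acetyl groups by retro-Claisen deacylation to filicinic acid F3. C-propionylation of F3 (EtCOCl, AlCl3, PhNO2, rt; the first acyl group deactivates the second site) comes back to the route at 16.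

Step 11 (fragment union). The o-quinone methide 17 may recombine with Me2NH, or the product may undergo retro-Michael scrambling to symmetric methylene-bridged dimers. The fallback reverses the polarity and sets out from 16 and 11. Mannich reaction of 16 (aq. CH2O, Me2NH, EtOH, 0 °C) gives 4-[(dimethylamino)methyl]-3,5-dihydroxy-6,6-dimethyl-2-propanoylcyclohexa-2,4-dien-1-one F4. Warming F4 with 11 in dioxane (80 °C) expels Me2NH to give the methylene trione 5-hydroxy-2,2-dimethyl-6-methylidene-4-propanoylcyclohex-4-ene-1,3-dione F5. The only free, doubly hydroxyl-activated ring carbon of 11 adds to this acceptor in a Michael (Friedel–Crafts-type conjugate) addition, and the route is rejoined at 18, bypassing 12.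

Step 3 (ortho-formylation). The hindered, very electron-rich phenol 5 could give diarylmethanes, or lose a MOM group to MgCl2 at reflux. The fallback sets out from 5 and separates C–C bond formation from oxidation using a boron template. PhB(OH)2, (CH2O)n and catalytic EtCO2H in toluene at reflux (Dean–Stark) give 5,7-bis(methoxymethoxy)-8-methyl-2-phenyl-4H-1,3,2-benzodioxaborinine F6, formed only at the ortho carbon. Transesterification with propane-1,3-diol releases the salicyl alcohol 6, this time isolated. MnO2 in CH2Cl2 at rt oxidises 6 and comes back to the route at 7.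

**Further compounds**
F1 | step 10 | 2,4-diacetylphloroglucinol, 1,1'-(2,4,6-trihydroxy-1,3-phenylene)di(ethan-1-one) | CC(=O)c1c(O)cc(O)c(C(C)=O)c1O
F2 | step 10 | 2,4-diacetyl-3,5-dihydroxy-6,6-dimethylcyclohexa-2,4-dien-1-one (diacetylfilicinic acid) | CC(=O)C1=C(O)C(C(C)=O)=C(O)C(C)(C)C1=O
F3 | step 10 | filicinic acid, 3,5-dihydroxy-4,4-dimethylcyclohexa-2,5-dien-1-one | CC1(C)C(O)=CC(=O)C=C1O
F4 | step 11 | 4-[(dimethylamino)methyl]-3,5-dihydroxy-6,6-dimethyl-2-propanoylcyclohexa-2,4-dien-1-one | CCC(=O)C1=C(O)C(CN(C)C)=C(O)C(C)(C)C1=O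
F5 | step 11 | 5-hydroxy-2,2-dimethyl-6-methylidene-4-propanoylcyclohex-4-ene-1,3-dione | CCC(=O)C1=C(O)C(=C)C(=O)C(C)(C)C1=O
F6 | step 3 | 5,7-bis(methoxymethoxy)-8-methyl-2-phenyl-4H-1,3,2-benzodioxaborinine | Cc1c(OCOC)cc(OCOC)c2COB(c3ccccc3)Oc12
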